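**Plan**

1. The heptane chain is numbered from C1 (the CH2 on the guaiacyl ring) to C7 (the CH2 on the syringyl ring). C1 is benzylic and para to a phenolic oxygen, and C3 (ketone) and C5 (carbinol) carry oxygen 1,3 to each other, so C1–C5 together with the C5 oxygen are the five carbons and the oxygen of a 2-aryl-oxan-4-ol.
2. Retrosynthesis: re-form the C1–O(C5) bond to give a cis-2,6-disubstituted oxan-4-one and reduce C3 to the ring carbinol. Then cut C1–C2 and C1–O of the oxane (Prins) into a protected vanillin and an (R)-homoallylic alcohol, and cut C4–C5 (allylation) and C6–C7 (olefination) back to syringaldehyde.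
3. Forward: the syringyl arm is grown linearly (C6–C7 by Wittig, C4–C5 by allylboration). The oxane, the only ring made, is closed in one step from alcohol and aldehyde, its carbinol is oxidised, and hydrogenolysis opens the ring at the benzylic C1–O bond while removing the protecting groups.
4. Stereochemistry: the single stereocentre (C5, R) comes from a reagent-controlled Brown allylboration and travels as C6 of the oxane. The two centres created in the ring closure are relayed from it and are destroyed again by oxidation and ring opening.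
5. Protecting groups: a benzyl ether on the syringyl phenol, and a benzyl carbonate on the vanillin phenol. The carbonate keeps that ring electron-poor during the cyclisation and leaves as toluene and CO2 in the last step.

Key step: step 7

**Route**

Step 1
Reactants: 1 syringaldehyde (4-hydroxy-3,5-dimethoxybenzaldehyde)
Product: 2 4-(benzyloxy)-3,5-dimethoxybenzaldehyde
Conditions: BnBr, K2CO3, DMF, 60 °C
Reagents that add atoms: benzyl bromide, BrCc1ccccc1
Why: Williamson etherification of the acidic, if flanked, phenol with benzyl bromide under K2CO3 is routine and installs a group that falls in the final hydrogenolysis.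

Step 2
Reactants: 2 4-(benzyloxy)-3,5-dimethoxybenzaldehyde; 3 methyl (triphenylphosphoranylidene)acetate
Product: 4 methyl (2E)-3-[4-(benzyloxy)-3,5-dimethoxyphenyl]prop-2-enoate
Conditions: toluene, 90 °C
Reagents that add atoms: none
Why: Wittig olefination of an aromatic aldehyde with a stabilised ylide should give the (E)-cinnamate (C6–C7 bond), and the alkene geometry is of no consequence because it is reduced next.

Step 3
Reactants: 4 methyl (2E)-3-[4-(benzyloxy)-3,5-dimethoxyphenyl]prop-2-enoate
Product: 5 methyl 3-[4-(benzyloxy)-3,5-dimethoxyphenyl]propanoate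
Conditions: NaBH4, NiCl2·6H2O (0.3 equiv), MeOH–THF, 0 °C
Reagents that add atoms: none
Why: Nickel boride conjugate reduction saturates the cinnamate C=C while sparing the ester and the aryl benzyl ether, which hydrogenation over palladium would not guarantee.

Step 4
Reactants: 5 methyl 3-[4-(benzyloxy)-3,5-dimethoxyphenyl]propanoate
Product: 6 3-[4-(benzyloxy)-3,5-dimethoxyphenyl]propanal
Conditions: iBu2AlH (1.05 equiv), CH2Cl2, −78 °C; MeOH quench at −78 °C, then aq. potassium sodium tartrate
Reagents that add atoms: none
Why: Partial reduction of the methyl ester with one equivalent of iBu2AlH at −78 °C should stop at the tetrahedral aluminium hemiacetal, which releases the aldehyde only on work-up.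

Step 5
Reactants: 6 3-[4-(benzyloxy)-3,5-dimethoxyphenyl]propanal; 7 allylmagnesium bromide
Product: 9 (3R)-1-[4-(benzyloxy)-3,5-dimethoxyphenyl]hex-5-en-3-ol, via diisopinocampheylborinate ester 8 (not isolated)
Conditions: (−)-Ipc2BOMe, 7, Et2O, −78 °C to rt; filter off magnesium salts; then 6, −78 °C or below; then 3 M NaOH, 30% H2O2, rt
Reagents that add atoms: none
Why: Brown asymmetric allylboration, in which (−)-Ipc2B(allyl), made from 7 and the (−)-Ipc2BOMe derived from (+)-α-pinene, delivers allyl to the Si face of the unbranched aldehyde through a chair six-membered transition state, so the (R)-carbinol (C5 of the target) is set by the reagent before oxidative work-up cleaves borinate 8.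

Step 6
Reactants: 10 vanillin (4-hydroxy-3-methoxybenzaldehyde)
Product: 11 benzyl (4-formyl-2-methoxyphenyl) carbonate
Conditions: CbzCl, Et3N, CH2Cl2, 0 °C to rt
Reagents that add atoms: benzyl chloroformate, O=C(Cl)OCc1ccccc1
Why: O-Acylation of the phenol with a chloroformate (carbonate formation) gives an aldehyde whose para oxygen is electron-poor for the Prins step yet is removable by hydrogenolysis.

Step 7
Reactants: 9 (3R)-1-[4-(benzyloxy)-3,5-dimethoxyphenyl]hex-5-en-3-ol; 11 benzyl (4-formyl-2-methoxyphenyl) carbonate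
Product: 13 benzyl 4-[(2R,4S,6R)-6-{2-[4-(benzyloxy)-3,5-dimethoxyphenyl]ethyl}-4-hydroxyoxan-2-yl]-2-methoxyphenyl carbonate (all-cis oxan-4-ol), via oxan-4-yl trifluoroacetate 12 (not isolated)
Conditions: 11 (1.3 equiv), CF3CO2H (15 equiv), CH2Cl2, 0 °C to rt; concentrate; then sat. aq. NaHCO3, MeOH, 0 °C
Reagents that add atoms: trifluoroacetic acid, OC(=O)C(F)(F)F
Why: TFA condenses 9 and 11 via the hemiacetal to the (E)-oxocarbenium ion (forming the chain C1–O bond, oxane C2–O1), the terminal alkene carbon attacks the oxocarbenium carbon through a chair transition state (forming chain C1–C2, oxane C2–C3), and the secondary oxan-4-yl cation is captured by trifluoroacetate to give 12, which bicarbonate hydrolyses to 13. The closest known reaction is the TFA-mediated Prins cyclisation of homoallylic alcohols with aromatic aldehydes to all-cis 2,6-disubstituted oxan-4-ols. The oxane closes in a 6-endo-trig mode with respect to the alkene. The new C2 centre is controlled by the existing C6 centre, since both substituents sit equatorial in the chair with an (E)-oxocarbenium ion (2,6-cis), and the new C4 centre by equatorial capture of the chair cation, giving (2R,4S,6R). The selectivity that matters is retention of the C6 configuration, because C2 and C4 are erased later: the C6–O bond of 9 is not benzylic and is never broken, and the carbonate-bearing, electron-poor aryl group denies the 2-oxonia-Cope isomer the ionisation to a benzylic cation and the aldehyde exchange that racemise alkoxy-substituted benzaldehyde cases. Chemoselectivity rests on the acid stability of the benzyl carbonate and benzyl ether and on cleaving the trifluoroacetate with bicarbonate, which is too mild to touch the aryl carbonate.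

Step 8
Reactants: 13 benzyl 4-[(2R,4S,6R)-6-{2-[4-(benzyloxy)-3,5-dimethoxyphenyl]ethyl}-4-hydroxyoxan-2-yl]-2-methoxyphenyl carbonate
Product: 14 benzyl 4-[(2R,6R)-6-{2-[4-(benzyloxy)-3,5-dimethoxyphenyl]ethyl}-4-oxooxan-2-yl]-2-methoxyphenyl carbonate (cis-2,6 oxan-4-one)
Conditions: Dess–Martin periodinane, NaHCO3, CH2Cl2, rt
Reagents that add atoms: none
Why: Dess–Martin oxidation of the secondary ring carbinol to the ketone is mild and buffered, so the aryl carbonate, the benzyl ether and the cis-2,6 ring centres (which scramble by oxa-Michael opening only under acid or base) should be unaffected while the C4 centre is deliberately erased.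

Step 9
Reactants: 14 benzyl 4-[(2R,6R)-6-{2-[4-(benzyloxy)-3,5-dimethoxyphenyl]ethyl}-4-oxooxan-2-yl]-2-methoxyphenyl carbonate
Product: 16 (5R)-5-hydroxy-7-(4-hydroxy-3,5-dimethoxyphenyl)-1-(4-hydroxy-3-methoxyphenyl)heptan-3-one, via bisphenol oxanone 15 (not isolated)
Conditions: H2 (3 bar), Pd(OH)2 on carbon, EtOAc–MeOH, rt
Reagents that add atoms: none
Why: Catalytic hydrogenolysis should first remove the benzyl ether and the benzyl carbonate (which then loses CO2) to give 15, whose benzylic C2–O1 bond, now activated by the para hydroxyl, is cleaved in the same way (hydrogenolysis of a cyclic benzylic ether, as in the opening of 2-aryl-oxolane lignans), leaving C1 as CH2 and the untouched C6–O bond as the (R)-C5 hydroxyl.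

**Compound list**

1 | syringaldehyde (4-hydroxy-3,5-dimethoxybenzaldehyde) | COc1cc(C=O)cc(OC)c1O | starting material
2 | 4-(benzyloxy)-3,5-dimethoxybenzaldehyde | COc1cc(C=O)cc(OC)c1OCc1ccccc1 | intermediate
3 | methyl (triphenylphosphoranylidene)acetate | COC(=O)C=P(c1ccccc1)(c1ccccc1)c1ccccc1 | starting material
4 | methyl (2E)-3-[4-(benzyloxy)-3,5-dimethoxyphenyl]prop-2-enoate | COC(=O)/C=C/c1cc(OC)c(OCc2ccccc2)c(OC)c1 | intermediate
5 | methyl 3-[4-(benzyloxy)-3,5-dimethoxyphenyl]propanoate | COC(=O)CCc1cc(OC)c(OCc2ccccc2)c(OC)c1 | intermediate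
6 | 3-[4-(benzyloxy)-3,5-dimethoxyphenyl]propanal | O=CCCc1cc(OC)c(OCc2ccccc2)c(OC)c1 | intermediate
7 | allylmagnesium bromide | C=CC[Mg]Br | starting material
8 | (3R)-1-[4-(benzyloxy)-3,5-dimethoxyphenyl]hex-5-en-3-yl diisopinocampheylborinate (both isopinocampheyl groups configured as in (−)-isopinocampheol, from (+)-α-pinene) | C=CC[C@H](OB([C@@H]1C[C@@H]2C[C@H]([C@H]1C)C2(C)C)[C@@H]1C[C@@H]2C[C@H]([C@H]1C)C2(C)C)CCc1cc(OC)c(OCc2ccccc2)c(OC)c1 | intermediate
9 | (3R)-1-[4-(benzyloxy)-3,5-dimethoxyphenyl]hex-5-en-3-ol | C=CC[C@H](O)CCc1cc(OC)c(OCc2ccccc2)c(OC)c1 | intermediate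
10 | vanillin (4-hydroxy-3-methoxybenzaldehyde) | COc1cc(C=O)ccc1O | starting material
11 | benzyl (4-formyl-2-methoxyphenyl) carbonate | COc1cc(C=O)ccc1OC(=O)OCc1ccccc1 | intermediate
12 | (2R,4S,6R)-2-{4-[(benzyloxycarbonyl)oxy]-3-methoxyphenyl}-6-{2-[4-(benzyloxy)-3,5-dimethoxyphenyl]ethyl}oxan-4-yl trifluoroacetate (all-cis) | O=C(O[C@@H]1C[C@H](c2ccc(OC(=O)OCc3ccccc3)c(OC)c2)O[C@H](CCc2cc(OC)c(OCc3ccccc3)c(OC)c2)C1)C(F)(F)F | intermediate
13 | benzyl 4-[(2R,4S,6R)-6-{2-[4-(benzyloxy)-3,5-dimethoxyphenyl]ethyl}-4-hydroxyoxan-2-yl]-2-methoxyphenyl carbonate (all-cis) | O[C@@H]1C[C@H](c2ccc(OC(=O)OCc3ccccc3)c(OC)c2)O[C@H](CCc2cc(OC)c(OCc3ccccc3)c(OC)c2)C1 | intermediate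
14 | benzyl 4-[(2R,6R)-6-{2-[4-(benzyloxy)-3,5-dimethoxyphenyl]ethyl}-4-oxooxan-2-yl]-2-methoxyphenyl carbonate (cis-2,6) | O=C1C[C@H](c2ccc(OC(=O)OCc3ccccc3)c(OC)c2)O[C@H](CCc2cc(OC)c(OCc3ccccc3)c(OC)c2)C1 | intermediate
15 | (2R,6R)-2-(4-hydroxy-3-methoxyphenyl)-6-[2-(4-hydroxy-3,5-dimethoxyphenyl)ethyl]oxan-4-one (cis-2,6) | O=C1C[C@H](c2ccc(O)c(OC)c2)O[C@H](CCc2cc(OC)c(O)c(OC)c2)C1 | intermediate
16 | (5R)-5-hydroxy-7-(4-hydroxy-3,5-dimethoxyphenyl)-1-(4-hydroxy-3-methoxyphenyl)heptan-3-one | COc1cc(CCC(=O)C[C@H](O)CCc2cc(OC)c(O)c(OC)c2)ccc1O | target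

**Step count**

Total: 9 steps. Longest linear sequence: 8 steps (steps 1–5 and 7–9, from syringaldehyde).

**Steps most likely to fail**

Step 7. The risk is erosion of the C6 configuration through 2-oxonia-Cope rearrangement with aldehyde exchange (which would also give symmetrical oxanes), or a sluggish cyclisation during which the acid-sensitive syringyl benzyl ether is lost. The fallback is a segment-coupling Prins, in which the C1–O bond is made first as an ester so that no free aldehyde or water is present when the oxocarbenium ion forms. It sets out from 9. Esterification with commercial 4-(benzyloxy)-3-methoxybenzoic acid (DCC, DMAP, CH2Cl2) should give (3R)-1-[4-(benzyloxy)-3,5-dimethoxyphenyl]hex-5-en-3-yl 4-(benzyloxy)-3-methoxybenzoate F1. Reductive acetylation (iBu2AlH at −78 °C, then Ac2O, pyridine, DMAP) should give the α-acetoxy ether F2. Ionisation with BF3·OEt2 and AcOH in CH2Cl2 at low temperature should close the same ring through the same chair to the all-cis 4-acetoxy oxane F3. Methanolysis (K2CO3, MeOH) should give the benzyl-ether oxan-4-ol F4, and Dess–Martin oxidation the benzyl-ether oxanone F5. Hydrogenolysis of F5 under the conditions of step 9 (through 15) comes back to the route at 16.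

Step 9. The risk is that the ring C–O bond resists hydrogenolysis once the benzyl groups are gone, so the reaction stalls at the bisphenol oxanone. A second risk is that traces of acid or base start a reversible oxa-Michael opening on the alkyl side of the ring, which would erode the C5 configuration. The fallback replaces surface hydrogenolysis of that bond by hydride transfer to a benzylic cation. It sets out from 14. A short hydrogenolysis (H2 at 1 bar, palladium on carbon, EtOAc) should remove only the benzyl ether and benzyl carbonate, and 15 is isolated. Ionic hydrogenation of 15 (Et3SiH, CF3CO2H, CH2Cl2, 0 °C) should then ionise only the para-hydroxybenzylic C2–O1 bond and reduce the resulting cation to CH2, coming back to the route at 16 with the C6–O bond untouched.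

Step 4. The risk is over-reduction of the ester to the primary alcohol, or incomplete conversion that leaves inseparable ester. The fallback is a two-step redox detour. It sets out from 5. Full reduction (LiAlH4, THF, 0 °C) should give 3-[4-(benzyloxy)-3,5-dimethoxyphenyl]propan-1-ol F6, and oxidation with Dess–Martin periodinane (CH2Cl2, rt) comes back to the route at 6.

**Further compounds**

F1 | step 7 | (3R)-1-[4-(benzyloxy)-3,5-dimethoxyphenyl]hex-5-en-3-yl 4-(benzyloxy)-3-methoxybenzoate | C=CC[C@H](OC(=O)c1ccc(OCc2ccccc2)c(OC)c1)CCc1cc(OC)c(OCc2ccccc2)c(OC)c1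
F2 | step 7 | [4-(benzyloxy)-3-methoxyphenyl]{[(3R)-1-[4-(benzyloxy)-3,5-dimethoxyphenyl]hex-5-en-3-yl]oxy}methyl acetate (both epimers at the acetal carbon) | C=CC[C@H](OC(OC(C)=O)c1ccc(OCc2ccccc2)c(OC)c1)CCc1cc(OC)c(OCc2ccccc2)c(OC)c1
F3 | step 7 | (2R,4S,6R)-2-[4-(benzyloxy)-3-methoxyphenyl]-6-{2-[4-(benzyloxy)-3,5-dimethoxyphenyl]ethyl}oxan-4-yl acetate | CC(=O)O[C@@H]1C[C@H](c2ccc(OCc3ccccc3)c(OC)c2)O[C@H](CCc2cc(OC)c(OCc3ccccc3)c(OC)c2)C1
F4 | step 7 | (2R,4S,6R)-2-[4-(benzyloxy)-3-methoxyphenyl]-6-{2-[4-(benzyloxy)-3,5-dimethoxyphenyl]ethyl}oxan-4-ol | O[C@@H]1C[C@H](c2ccc(OCc3ccccc3)c(OC)c2)O[C@H](CCc2cc(OC)c(OCc3ccccc3)c(OC)c2)C1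
F5 | step 7 | (2R,6R)-2-[4-(benzyloxy)-3-methoxyphenyl]-6-{2-[4-(benzyloxy)-3,5-dimethoxyphenyl]ethyl}oxan-4-one | O=C1C[C@H](c2ccc(OCc3ccccc3)c(OC)c2)O[C@H](CCc2cc(OC)c(OCc3ccccc3)c(OC)c2)C1
F0 | step 9 | none | none
F6 | step 4 | 3-[4-(benzyloxy)-3,5-dimethoxyphenyl]propan-1-ol | OCCCc1cc(OC)c(OCc2ccccc2)c(OC)c1
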